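Retrosynthetic cuts of the target (7-O-methylagathisflavone: apigenin unit 2 bonded through C8'' to C6 of 7-O-methylapigenin unit 1), in order: four O-benzyl bonds, O1-C2 (ring C, unit 1), C4a-C5 (ring A, unit 1), C4-C4a, and the C6-C8'' axis.
Enabling feature: carbons C4a, C5, C6, C7, C8 and C8a of ring A in unit 1 show the 1-acyl-2,4,6-trioxygenated pattern of a folded polyketide, with unit 2 on C6 and a methyl group on O7 alone. C5-C6-C7-C8-C8a with their oxygens are therefore C2-C3-C4-C5-C6 of a 3-aryl-4-methoxy-2-pyrone, and C4a is its 6-methyl carbon.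
Forward, part 1: ring A of unit 2 is bought as phloroacetophenone and ring C is closed from a beta-diketone. C8'' is then iodinated and borylated, and Suzuki coupling to a 3-bromopyrone sets the axis.
Forward, part 2: a Weinreb acylation at the pyrone methyl group adds C4, C3, C2 and ring B, with the C2 ketone kept as a dioxolane so that only one folding mode remains.
Forward, part 3: Mg(OMe)2 opens the pyrone and refolds it into carbocyclic ring A, aqueous acid unmasks C2 and closes ring C, and hydrogenolysis ends the route.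
Stereochemistry: there is no stereocentre. The only stereogenic element is the C6-C8'' axis, which forms racemic.

Key step: step 11

Assumption: the target SMILES carries no descriptor for the hindered C6-C8'' axis, so the racemic atropisomer mixture is taken as the target.

Step 1
Reactants: 1 2',4',6'-trihydroxyacetophenone
Product: 2 1-[2,4-bis(benzyloxy)-6-hydroxyphenyl]ethan-1-one
Conditions: BnBr (2.1 equiv), K2CO3 (2.2 equiv), DMF, rt to 60 °C
Reagents that add atoms: benzyl bromide, BrCc1ccccc1
Why: Williamson etherification in which the 4-OH and one of the two equivalent ortho hydroxyls are alkylated, while the last hydroxyl is tied up in a hydrogen bond to the acetyl carbonyl and stays free when the bromide is limited to two equivalents.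

Step 2
Reactants: 2 1-[2,4-bis(benzyloxy)-6-hydroxyphenyl]ethan-1-one; 3 4-(benzyloxy)benzoyl chloride
Product: 4 1-[2,4-bis(benzyloxy)-6-hydroxyphenyl]-3-[4-(benzyloxy)phenyl]propane-1,3-dione
Conditions: LiN(SiMe3)2 (3.2 equiv), THF, -78 to -10 °C; then 3, -78 °C to rt; aq HCl
Reagents that add atoms: none
Why: Crossed Claisen C-acylation of the lithium phenoxide-enolate dianion (the direct variant of the Baker-Venkataraman sequence), the third equivalent of base taking up the acidic beta-diketone proton so that a second acylation is suppressed.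

Step 3
Reactants: 4 1-[2,4-bis(benzyloxy)-6-hydroxyphenyl]-3-[4-(benzyloxy)phenyl]propane-1,3-dione
Product: 5 5,7-bis(benzyloxy)-2-[4-(benzyloxy)phenyl]-4H-chromen-4-one (tri-O-benzylapigenin)
Conditions: NaOAc, AcOH, 110 °C
Reagents that add atoms: none
Why: Cyclodehydration of an o-hydroxyaryl beta-diketone (cyclic hemiketal, then loss of water), the standard closure of flavone ring C, run in buffered acetic acid so that the benzyl ethers are left alone.

Step 4
Reactants: 5 tri-O-benzylapigenin
Product: 6 5,7-bis(benzyloxy)-2-[4-(benzyloxy)phenyl]-8-iodo-4H-chromen-4-one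
Conditions: NIS (1.1 equiv), CF3CO2H (0.3 equiv), MeCN/CH2Cl2, 0 °C to rt, dark
Reagents that add atoms: N-iodosuccinimide, O=C1CCC(=O)N1I
Why: Electrophilic aromatic iodination, which with O5 alkylated goes to C8 because that carbon is flanked by one benzyloxy group and the small ring oxygen, whereas C6 lies between two benzyloxy groups and ring B and C3 are deactivated by the enone.

Step 5
Reactants: 6 8-iodo-tri-O-benzylapigenin
Product: 7 5,7-bis(benzyloxy)-2-[4-(benzyloxy)phenyl]-8-(4,4,5,5-tetramethyl-1,3,2-dioxaborolan-2-yl)-4H-chromen-4-one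
Conditions: HBpin (2 equiv), PdCl2(MeCN)2 (3 mol %), SPhos (12 mol %), Et3N (3 equiv), 1,4-dioxane, 80 °C
Reagents that add atoms: pinacolborane, CC1(C)OBOC1(C)C
Why: Miyaura-Masuda borylation of an aryl iodide with pinacolborane, chosen because the bulky electron-rich phosphine copes with doubly ortho-substituted, electron-rich halides and the amine base spares the flavone carbonyl system.

Step 6
Reactants: 8 4-methoxy-6-methyl-2H-pyran-2-one
Product: 9 3-bromo-4-methoxy-6-methyl-2H-pyran-2-one
Conditions: NBS (1.05 equiv), MeCN, rt, dark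
Reagents that add atoms: N-bromosuccinimide, O=C1CCC(=O)N1Br
Why: Electrophilic bromination at C3, the nucleophilic alpha-carbon of the beta-methoxy enoate, under ionic conditions that leave the allylic methyl group untouched.

Step 7
Reactants: 7 tri-O-benzylapigenin 8-boronate; 9 3-bromo-4-methoxy-6-methyl-2H-pyran-2-one
Product: 10 5,7-bis(benzyloxy)-2-[4-(benzyloxy)phenyl]-8-(4-methoxy-6-methyl-2-oxo-2H-pyran-3-yl)-4H-chromen-4-one
Conditions: Pd(OAc)2 (5 mol %), SPhos (10 mol %), K3PO4 (3 equiv), toluene/H2O, 80 °C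
Reagents that add atoms: none
Why: Suzuki-Miyaura coupling in which oxidative addition into the electron-poor C3-Br bond is easy and the groups beside it (a carbonyl oxygen and a methoxy group on a planar heterocycle) are small, so the crowded axis is built before ring A exists as an arene.

Step 8
Reactants: 3 4-(benzyloxy)benzoyl chloride; 11 N-methoxy-N-methylacetamide
Product: 12 3-[4-(benzyloxy)phenyl]-N-methoxy-N-methyl-3-oxopropanamide
Conditions: 11 (2.1 equiv), LiN(iPr)2 (2.1 equiv), THF, -78 °C; then 3 (1 equiv), -78 °C; aq NH4Cl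
Reagents that add atoms: none
Why: Crossed Claisen acylation of the lithium enolate of a Weinreb acetamide with an acid chloride, the second equivalent of enolate deprotonating the beta-keto amide as it forms.

Step 9
Reactants: 12 3-[4-(benzyloxy)phenyl]-N-methoxy-N-methyl-3-oxopropanamide
Product: 13 2-{2-[4-(benzyloxy)phenyl]-1,3-dioxolan-2-yl}-N-methoxy-N-methylacetamide
Conditions: Me3SiOCH2CH2OSiMe3 (2 equiv), Me3SiOTf (10 mol %), CH2Cl2, -78 °C to rt; then pyridine
Reagents that add atoms: 1,2-bis(trimethylsilyloxy)ethane, C[Si](C)(C)OCCO[Si](C)(C)C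
Why: Noyori ketalisation, made irreversible by formation of hexamethyldisiloxane so that even the conjugated p-alkoxyaryl ketone is converted, which removes the acidic methylene proton of the aroylacetyl unit.

Step 10
Reactants: 10 8-(4-methoxy-6-methyl-2-oxopyran-3-yl)-tri-O-benzylapigenin; 13 dioxolane Weinreb amide
Product: 14 3-(tri-O-benzylapigenin-8-yl)-6-{3-[2-(4-benzyloxyphenyl)-1,3-dioxolan-2-yl]-2-oxopropyl}-4-methoxy-2H-pyran-2-one
Conditions: LiN(SiMe3)2 (1.1 equiv), THF, -78 °C; then 13 (1.3 equiv), -78 to 0 °C; aq NH4Cl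
Reagents that add atoms: none
Why: Weinreb ketone synthesis with a vinylogous ester enolate: the base removes a proton only from the 6-methyl group (pyrone C3 is blocked and the vinylic C3''-H of the flavone is far less acidic), the dienolate reacts at its gamma-carbon, the chelated tetrahedral adduct lasts until the quench so the acidic product never meets unreacted anion, and the dioxolane deprives the acyl donor of the beta-diketone proton that would otherwise quench that anion.

Step 11
Reactants: 14 3-(tri-O-benzylapigenin-8-yl)-6-{3-[2-(4-benzyloxyphenyl)-1,3-dioxolan-2-yl]-2-oxopropyl}-4-methoxy-2H-pyran-2-one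
Product: 16 1-[3-(tri-O-benzylapigenin-8-yl)-2,6-dihydroxy-4-methoxyphenyl]-2-[2-(4-benzyloxyphenyl)-1,3-dioxolan-2-yl]ethan-1-one, via ring-opened enol-ether diketo ester 15 (not isolated)
Conditions: Mg(OMe)2 (8 equiv, solution in MeOH), MeOH/THF, reflux; cold aq NH4Cl
Reagents that add atoms: none
Why: Methoxide from Mg(OMe)2 adds to the lactone carbonyl (the future C5) and releases the C8a oxygen as an enolate, giving the magnesium chelate of ester 15, whose tetrasubstituted C6=C7 double bond keeps the ester carbon and the C8 methylene on the same side, as they were in the pyrone. C4a, the central carbon of the C8a/C4 beta-diketonate, then attacks the ester carbonyl, methoxide leaves, and tautomerisation to the magnesium bis-phenoxide is irreversible and drains the reversible lactone opening. The closest known reaction type is the Mg(OMe)2-induced Claisen (Dieckmann-type) folding of 6-(2-oxoalkyl)-2-pyrones and 3,5,7-triketo esters into acylphloroglucinols. Ring A closes in the 6-(enolexo)-exo-trig mode, with the C4-C4a enolate bond outside and the ester C=O exo to the new six-membered ring; no stereocentre arises and the axis stays racemic. The selectivity needed is Claisen folding over aldol, Michael and O-cyclisation paths: C6 is fully substituted and cannot act as a donor, and the dioxolane removes the aryl ketone as an acceptor and leaves C3 only singly activated, so C4a is the one stabilised carbanion and C5 the one carbonyl it can reach through a six-membered transition state. Exchange of the C7 methoxy group by methoxide is degenerate, so the methylation pattern passes through unchanged.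

Step 12
Reactants: 16 1-[3-(tri-O-benzylapigenin-8-yl)-2,6-dihydroxy-4-methoxyphenyl]-2-[2-(4-benzyloxyphenyl)-1,3-dioxolan-2-yl]ethan-1-one
Product: 18 4',5'',7'',4'''-tetra-O-benzyl-7-O-methylagathisflavone, via free beta-diketone 17 (not isolated)
Conditions: 1 M aq HCl, THF/MeOH, rt to 50 °C
Reagents that add atoms: none
Why: Acetal hydrolysis followed by acid-catalysed cyclodehydration of the o-hydroxyaryl beta-diketone, in which the hydroxyl beside the axis is buttressed into the stronger hydrogen bond with the C4 carbonyl and becomes 5-OH, so the side chain faces the open hydroxyl para to the axis, which adds to C2 and gives the 6-linked flavone.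

Step 13
Reactants: 18 4',5'',7'',4'''-tetra-O-benzyl-7-O-methylagathisflavone
Product: 19 7-O-methylagathisflavone (CNP0246647.0)
Conditions: H2 (1 atm), Pd/C (10 wt %), THF/MeOH, rt
Reagents that add atoms: none
Why: Catalytic hydrogenolysis of four aryl benzyl ethers, a standard last step for flavones, which at one atmosphere leaves the methyl ether, both pyranone double bonds and the biaryl bond intact.

Compound list
1 | 2',4',6'-trihydroxyacetophenone | CC(=O)c1c(O)cc(O)cc1O | starting material
2 | 1-[2,4-bis(benzyloxy)-6-hydroxyphenyl]ethan-1-one | CC(=O)c1c(O)cc(OCc2ccccc2)cc1OCc1ccccc1 | intermediate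
3 | 4-(benzyloxy)benzoyl chloride | O=C(Cl)c1ccc(OCc2ccccc2)cc1 | starting material
4 | 1-[2,4-bis(benzyloxy)-6-hydroxyphenyl]-3-[4-(benzyloxy)phenyl]propane-1,3-dione | O=C(CC(=O)c1c(O)cc(OCc2ccccc2)cc1OCc1ccccc1)c1ccc(OCc2ccccc2)cc1 | intermediate
5 | 5,7-bis(benzyloxy)-2-[4-(benzyloxy)phenyl]-4H-chromen-4-one (tri-O-benzylapigenin) | O=c1cc(-c2ccc(OCc3ccccc3)cc2)oc2cc(OCc3ccccc3)cc(OCc3ccccc3)c12 | intermediate
6 | 5,7-bis(benzyloxy)-2-[4-(benzyloxy)phenyl]-8-iodo-4H-chromen-4-one | O=c1cc(-c2ccc(OCc3ccccc3)cc2)oc2c(I)c(OCc3ccccc3)cc(OCc3ccccc3)c12 | intermediate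
7 | 5,7-bis(benzyloxy)-2-[4-(benzyloxy)phenyl]-8-(4,4,5,5-tetramethyl-1,3,2-dioxaborolan-2-yl)-4H-chromen-4-one | CC1(C)OB(OC1(C)C)c1c(OCc2ccccc2)cc(OCc2ccccc2)c2c(=O)cc(-c3ccc(OCc4ccccc4)cc3)oc12 | intermediate
8 | 4-methoxy-6-methyl-2H-pyran-2-one | COC1=CC(=O)OC(C)=C1 | starting material
9 | 3-bromo-4-methoxy-6-methyl-2H-pyran-2-one | COC1=C(Br)C(=O)OC(C)=C1 | intermediate
10 | 5,7-bis(benzyloxy)-2-[4-(benzyloxy)phenyl]-8-(4-methoxy-6-methyl-2-oxo-2H-pyran-3-yl)-4H-chromen-4-one | COC1=C(-c2c(OCc3ccccc3)cc(OCc3ccccc3)c3c(=O)cc(-c4ccc(OCc5ccccc5)cc4)oc23)C(=O)OC(C)=C1 | intermediate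
11 | N-methoxy-N-methylacetamide | CC(=O)N(C)OC | starting material
12 | 3-[4-(benzyloxy)phenyl]-N-methoxy-N-methyl-3-oxopropanamide | CON(C)C(=O)CC(=O)c1ccc(OCc2ccccc2)cc1 | intermediate
13 | 2-{2-[4-(benzyloxy)phenyl]-1,3-dioxolan-2-yl}-N-methoxy-N-methylacetamide | CON(C)C(=O)CC1(c2ccc(OCc3ccccc3)cc2)OCCO1 | intermediate
14 | 3-(tri-O-benzylapigenin-8-yl)-6-{3-[2-(4-benzyloxyphenyl)-1,3-dioxolan-2-yl]-2-oxopropyl}-4-methoxy-2H-pyran-2-one | COC1=C(-c2c(OCc3ccccc3)cc(OCc3ccccc3)c3c(=O)cc(-c4ccc(OCc5ccccc5)cc4)oc23)C(=O)OC(CC(=O)CC2(c3ccc(OCc4ccccc4)cc3)OCCO2)=C1 | intermediate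
15 | methyl (2E)-2-(tri-O-benzylapigenin-8-yl)-8-[2-(4-benzyloxyphenyl)-1,3-dioxolan-2-yl]-3-methoxy-5,7-dioxooct-2-enoate (not isolated) | COC(=O)/C(c1c(OCc2ccccc2)cc(OCc2ccccc2)c2c(=O)cc(-c3ccc(OCc4ccccc4)cc3)oc12)=C(/OC)CC(=O)CC(=O)CC1(c2ccc(OCc3ccccc3)cc2)OCCO1 | intermediate
16 | 1-[3-(tri-O-benzylapigenin-8-yl)-2,6-dihydroxy-4-methoxyphenyl]-2-[2-(4-benzyloxyphenyl)-1,3-dioxolan-2-yl]ethan-1-one | COc1cc(O)c(C(=O)CC2(c3ccc(OCc4ccccc4)cc3)OCCO2)c(O)c1-c1c(OCc2ccccc2)cc(OCc2ccccc2)c2c(=O)cc(-c3ccc(OCc4ccccc4)cc3)oc12 | intermediate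
17 | 1-[3-(tri-O-benzylapigenin-8-yl)-2,6-dihydroxy-4-methoxyphenyl]-3-[4-(benzyloxy)phenyl]propane-1,3-dione (not isolated) | COc1cc(O)c(C(=O)CC(=O)c2ccc(OCc3ccccc3)cc2)c(O)c1-c1c(OCc2ccccc2)cc(OCc2ccccc2)c2c(=O)cc(-c3ccc(OCc4ccccc4)cc3)oc12 | intermediate
18 | 6-{5,7-bis(benzyloxy)-2-[4-(benzyloxy)phenyl]-4-oxo-4H-chromen-8-yl}-2-[4-(benzyloxy)phenyl]-5-hydroxy-7-methoxy-4H-chromen-4-one (4',5'',7'',4'''-tetra-O-benzyl-7-O-methylagathisflavone) | COc1cc2oc(-c3ccc(OCc4ccccc4)cc3)cc(=O)c2c(O)c1-c1c(OCc2ccccc2)cc(OCc2ccccc2)c2c(=O)cc(-c3ccc(OCc4ccccc4)cc3)oc12 | intermediate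
19 | 7-O-methylagathisflavone (CNP0246647.0), racemic about the C6-C8'' axis | COc1cc2oc(-c3ccc(O)cc3)cc(=O)c2c(O)c1-c1c(O)cc(O)c2c(=O)cc(-c3ccc(O)cc3)oc12 | target

Total step count: 13.
Longest linear sequence: 10 steps (steps 1, 2, 3, 4, 5, 7, 10, 11, 12, 13).

Steps most likely to fail

**Step 11.** The lactone carbonyl, and after opening the ester carbonyl, stand next to a fourfold ortho-substituted axis.
- Ring opening may therefore not proceed far enough.
- Carbon-carbon closure may also lose to methanolytic retro-Claisen cleavage of the side chain or to O-cyclisation of the chain.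

The fallback gives up the folding and joins two finished flavones, setting out from boronate 7. Purchased genkwanin F1 would be benzylated at O4' (BnBr, K2CO3, acetone, reflux; the chelated 5-OH stays free) to 4'-O-benzylgenkwanin F2. Iodination at C6 under the direction of the free 5-OH (BnMe3N[ICl2], CaCO3, CH2Cl2/MeOH) would give 4'-O-benzyl-6-iodogenkwanin F3. Suzuki-Miyaura coupling of this iodide with 7 (Pd(OAc)2, SPhos, K3PO4, toluene/H2O) comes back to the route at 18.

**Step 7.** Protodeboronation of the doubly ortho-oxygenated boronate may outrun transmetalation, and reductive elimination at the crowded axis may be slow.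

The fallback reverses the polarity and changes the metal, which also makes step 5 unnecessary. It sets out from bromide 9 and iodide 6. Compound 9 would be stannylated (Me3SnSnMe3, Pd(PPh3)4, toluene, 100 °C) to 4-methoxy-6-methyl-3-(trimethylstannyl)-2H-pyran-2-one F4. A copper-assisted Stille coupling of this stannane with 6 (Pd(PPh3)4, CuI, CsF, DMF, 45 °C) comes back at 10.

**Step 12.** Site selectivity between the two phenols may be poor, because ring closure points the new O-C bond away from the flanking group and so feels little of the bulk of the axis.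

The fallback tells the two oxygens apart by an intermolecular reaction, which does feel that bulk. It sets out from 16.
- MOMCl and iPr2NEt (CH2Cl2, 0 °C) should etherify only the open hydroxyl para to the axis, giving mono-MOM ether F5.
- BnBr and Cs2CO3 (DMF, 50 °C) would then cap the hydroxyl beside the axis, giving MOM benzyl diether F6.
- Aqueous HCl in THF/MeOH removes the MOM group and the dioxolane and can close ring C only on the freed oxygen, giving penta-O-benzyl ether F7.
- Hydrogenolysis under the conditions of step 13 comes back at 19.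

Further compounds
F1 | step 11 | genkwanin (5,4'-dihydroxy-7-methoxyflavone, purchased) | COc1cc(O)c2c(=O)cc(-c3ccc(O)cc3)oc2c1
F2 | step 11 | 4'-O-benzylgenkwanin | COc1cc(O)c2c(=O)cc(-c3ccc(OCc4ccccc4)cc3)oc2c1
F3 | step 11 | 4'-O-benzyl-6-iodogenkwanin | COc1cc2oc(-c3ccc(OCc4ccccc4)cc3)cc(=O)c2c(O)c1I
F4 | step 7 | 4-methoxy-6-methyl-3-(trimethylstannyl)-2H-pyran-2-one | COC1=C([Sn](C)(C)C)C(=O)OC(C)=C1
F5 | step 12 | mono-MOM ether of 16 (MOM on the oxygen para to the axis, hydroxyl beside the axis free) | COCOc1cc(OC)c(-c2c(OCc3ccccc3)cc(OCc3ccccc3)c3c(=O)cc(-c4ccc(OCc5ccccc5)cc4)oc23)c(O)c1C(=O)CC1(c2ccc(OCc3ccccc3)cc2)OCCO1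
F6 | step 12 | MOM benzyl diether of 16 (benzyl on the oxygen beside the axis) | COCOc1cc(OC)c(-c2c(OCc3ccccc3)cc(OCc3ccccc3)c3c(=O)cc(-c4ccc(OCc5ccccc5)cc4)oc23)c(OCc2ccccc2)c1C(=O)CC1(c2ccc(OCc3ccccc3)cc2)OCCO1
F7 | step 12 | 5,4',5'',7'',4'''-penta-O-benzyl-7-O-methylagathisflavone | COc1cc2oc(-c3ccc(OCc4ccccc4)cc3)cc(=O)c2c(OCc2ccccc2)c1-c1c(OCc2ccccc2)cc(OCc2ccccc2)c2c(=O)cc(-c3ccc(OCc4ccccc4)cc3)oc12
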